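The earlier runs and the new flasks hold the same amounts of starting complex and incoming ligand and differ in their scavenger, so the question is how much scavenger the exchanges call for.

| flask | starting complex | incoming ligand | scavenger | remark | time |
|---|---|---|---|---|---|
| Wednesday's | 0.20 M | 3 equiv | 1.5 equiv | run made earlier |  |
| Sunday's | 0.20 M | 3 equiv | 3.2 equiv | run made earlier |  |
| green | 0.20 M | 3.00 equiv | 1.20 equiv |  | 5.0 min |
| ochre | 0.20 M | 3.00 equiv | 1.60 equiv |  | 5.0 min |
| teal | 0.20 M | 3.00 equiv | 2.00 equiv |  | 5.0 min |

- part of the starting complex that has reacted at the end, green
- part of the starting complex that has reacted at the end, ochre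
- part of the starting complex that has reacted at the end, teal
- what raising the equivalents of scavenger from its lowest to its highest value here does to the part of the starting complex that has reacted (changes below 5 percentage points count as none) (it rises / it falls / no change)



| run | time / min | starting complex / % | complex with one exchanged / % |
|---|---|---|---|
| Wednesday's | 0.333 | 77.1 | 18.7 |
| Wednesday's | 1.00 | 59.6 | 27.0 |
| Wednesday's | 2.00 | 51.2 | 29.6 |
| Wednesday's | 2.50 | 49.8 | 29.7 |
| Wednesday's | 4.00 | 48.8 | 29.5 |
| Wednesday's | 5.00 | 48.4 | 29.4 |
| Sunday's | 0.417 | 74.3 | 20.4 |
| Sunday's | 0.667 | 65.6 | 24.5 |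
| Sunday's | 1.00 | 59.3 | 27.0 |
| Sunday's | 2.00 | 51.2 | 28.6 |
| Sunday's | 3.00 | 48.9 | 30.0 |
| Sunday's | 5.00 | 48.8 | 29.5 |

(each reading ± 0.3 percentage points)

Read row against row. Sunday's flask carries twice Wednesday's scavenger, yet at 1.00 min the starting complex stands at 59.6% and 59.3%, and at 5.00 min at 48.4% and 48.8%. Those pairs lie within the scatter. The complex with one exchanged ends at 29.4% and 29.5%.

Now read column against column. We take the 22.2% missing from Wednesday's last row to be doubly exchanged. Counting the singly exchanged once and the rest twice, that row gives 0.738 equiv for the exchange count, the exchanges made per starting complex charged. If each exchange frees one ligand for one scavenger, this count is the scavenger's bill. Green, the leanest flask, has 1.20 equiv to pay it, so we do not expect scavenger to be the limiting reagent there. The count also covers just a quarter of the incoming ligand charged, and these readings do not show where the rest of that charge went. Our own reckoning puts each new flask at the earlier mean, 51.4% reacted.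

The forecast says the same: 51.4% for green, 51.4% for ochre, 51.4% for teal, so no change, since “Even 1.2 equiv of scavenger would still be in excess”.

Green gives 51.3%, ochre 51.5%, teal 51.6%: no change, with a difference of 0.29 percentage points from the lowest scavenger charge to the highest, so the forecast held. At 5.00 min green keeps 0.19% of its incoming ligand, less than the 39% of its scavenger. The exchange count puts that scavenger at 38.5% of its charge.

    starting complex + incoming ligand ⇌ leaving ligand + complex with one exchanged (K = 0.150, k = 0.0260 M⁻¹ s⁻¹)
    complex with one exchanged + incoming ligand ⇌ leaving ligand + complex with two exchanged (K = 0.160, k = 0.0390 M⁻¹ s⁻¹)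
    leaving ligand + starting complex ⇌ idle adduct, settled at all times (K = 2.10 M⁻¹)
    scavenger + leaving ligand → scavenged by-product (k = 5.00 M⁻¹ s⁻¹)
    incoming ligand → decomposed reagent (k = 0.0160 s⁻¹)

Take the neighbour of teal charged with 12.0 equiv of incoming ligand. The same share of its charge gives 2.95 equiv of exchanges, over the two a complex can take, so we expect a count near two against 2.00 equiv of scavenger. Computed, it holds 8.28% singly and 87.5% doubly exchanged, a count of 1.83 equiv, with 8.41% of its scavenger left.

The earlier runs and the new flask are calculated with constants of no real substance; scatter was added.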